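**Plan**

- Retrosynthesis: the 3-O-benzyl and 5-O-methyl groups are put back first. Ring B is then cut at C1'–C6' and unfolded into a 5-methoxy-4-pyranone joined to chromone C2 through a CH2. The CH2–C2 bond is cut next (zinc/palladium coupling), then C2 itself (formamide acetal carbon) and the aryl–CO bond of ring A (Friedel–Crafts).
- Feature used: ring B has oxygens on C2' and C4' (meta), a methoxy on C5' and hydrogens on C3' and C6'. These are O1, the C4 carbonyl oxygen, the 5-methoxy group, C3–H and C6–H of O-methylated kojic acid, whose side-chain carbon becomes C1'.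
- Forward order: ring A ketone, then ring C (chromone), then the pyranone attached at C2, then the pyranone refolded into ring B by base, then deprotection.
- Stereochemistry: the target has no stereocentre and no stereogenic double bond, so nothing has to be set.

Key step: step 6

Assumption: 1,2,3,5-tetramethoxybenzene (1) is taken as a purchasable compound (otherwise one O-methylation of 3,4,5-trimethoxyphenol).

**Route**

Step 1
Reactants: 1 1,2,3,5-tetramethoxybenzene; 2 benzyloxyacetyl chloride
Product: 4 2-(benzyloxy)-1-(2-hydroxy-3,4,6-trimethoxyphenyl)ethan-1-one, via tetramethoxyphenyl ketone 3 (not isolated)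
Conditions: AlCl3 (1.3 equiv), Et2O, 0 °C → rt; then ice, 1 M HCl
Reagents that add atoms: none
Why: Friedel–Crafts acylation can only occur at the two equivalent free positions of the symmetric arene, and the aluminium held on the new carbonyl should then cleave the ortho-methoxy group that is buttressed by a neighbouring methoxy (chelation-controlled demethylation), the ether solvent and the near-stoichiometric AlCl3 sparing the benzyl ether.

Step 2
Reactants: 4 2-(benzyloxy)-1-(2-hydroxy-3,4,6-trimethoxyphenyl)ethan-1-one
Product: 6 3-(benzyloxy)-5,7,8-trimethoxy-4H-chromen-4-one, via enaminone 5 (not isolated)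
Conditions: DMF-DMA (3 equiv), toluene, 100 °C; then AcOH, 60 °C
Reagents that add atoms: N,N-dimethylformamide dimethyl acetal, COC(OC)N(C)C
Why: The α-methylene between the carbonyl and the benzyloxy group condenses with the amide acetal, and the chelated phenol then adds to the enamine carbon and expels dimethylamine (enaminone route to 2-unsubstituted chromones, as used for isoflavones from deoxybenzoins).

Step 3
Reactants: 7 kojic acid
Product: 8 2-(hydroxymethyl)-5-methoxy-4H-pyran-4-one
Conditions: MeI, K2CO3, acetone, reflux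
Reagents that add atoms: iodomethane, CI
Why: Williamson etherification in which the acidic enolic 5-hydroxyl is alkylated selectively over the primary alcohol.

Step 4
Reactants: 8 2-(hydroxymethyl)-5-methoxy-4H-pyran-4-one
Product: 9 2-(chloromethyl)-5-methoxy-4H-pyran-4-one
Conditions: SOCl2, CH2Cl2, 0 °C → rt
Reagents that add atoms: thionyl chloride, O=S(Cl)Cl
Why: Chlorodehydroxylation of the primary alcohol through its chlorosulfite, the standard conversion of kojic acid derivatives into their chloromethyl compounds; the pyranone is inert to acid.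

Step 5
Reactants: 6 3-(benzyloxy)-5,7,8-trimethoxy-4H-chromen-4-one; 9 2-(chloromethyl)-5-methoxy-4H-pyran-4-one
Product: 11 3-(benzyloxy)-5,7,8-trimethoxy-2-[(5-methoxy-4-oxo-4H-pyran-2-yl)methyl]-4H-chromen-4-one, via chromon-2-ylzinc chloride 10 (not isolated)
Conditions: 6 (1.2 equiv), TMPZnCl·LiCl (1.3 equiv), THF, 25 °C; then 9 (1.0 equiv), Pd(OAc)2 (3 mol %), SPhos (6 mol %), 25 → 50 °C
Reagents that add atoms: none
Why: The mild TMP-zinc amide base should zincate the only C–H of the pyranone ring of 6 (C2–H, flanked by O1 and the 3-benzyloxy oxygen, C3 being blocked), and the resulting alkenylzinc couples with the benzylic-type chloride under zerovalent palladium catalysis (Negishi sp2–sp3 coupling), conditions that tolerate both carbonyl groups.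

Step 6
Reactants: 11 3-(benzyloxy)-5,7,8-trimethoxy-2-[(5-methoxy-4-oxo-4H-pyran-2-yl)methyl]-4H-chromen-4-one
Product: 13 3-(benzyloxy)-2-(2,4-dihydroxy-5-methoxyphenyl)-5,7,8-trimethoxy-4H-chromen-4-one, via ring-opened tricarbonyl enolate 12 (not isolated)
Conditions: KOH (2 M aq, 6 equiv), MeOH, degassed, argon, 25 → 45 °C; then 1 M HCl to pH 3
Reagents that add atoms: none
Why: Hydroxide adds to the unsubstituted C6 of the 5-methoxy-4-pyranone and the ring opens to the enolate of tricarbonyl 12, in which the former ring oxygen has become the C2' ketone and C6 a formyl carbon. The methylene between chromone C2 and that ketone, acidified by the ketone and vinylogously by the chromone C4 carbonyl, then adds to the formyl carbon (intramolecular aldol, 6-(enolendo)-exo-trig, forming C1'–C6'); loss of water and enolisation of the two ring ketones aromatise ring B, which makes the sequence irreversible. The closest known reaction is the base-induced conversion of 2-alkyl-4-pyranones, through their 1,3,5-tricarbonyl forms, into orcinol-type resorcinols. No stereocentre is formed. The selectivity needed is carbon cyclisation through C1' and not through the central C3' methylene or back through oxygen: attack from C3' would close a four-membered ring and O-closure only regenerates the pyranone reversibly, so the arene is the only exit from the equilibrium. Mild temperature and exclusion of air are chosen because the electron-rich 3-benzyloxy-5,7,8-trimethoxychromone should be less electrophilic than the monocyclic pyranone and the phenolate of the product is oxidisable.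

Step 7
Reactants: 13 3-(benzyloxy)-2-(2,4-dihydroxy-5-methoxyphenyl)-5,7,8-trimethoxy-4H-chromen-4-one
Product: 14 2-(2,4-dihydroxy-5-methoxyphenyl)-3,5-dihydroxy-7,8-dimethoxy-4H-chromen-4-one
Conditions: BCl3 (1 M in CH2Cl2, 6 equiv), pentamethylbenzene (3 equiv), CH2Cl2, −78 → 20 °C; then H2O
Reagents that add atoms: none
Why: Lewis-acid ether cleavage in which BCl3 ionises the 3-O-benzyl ether (the benzyl cation being trapped by pentamethylbenzene so that the resorcinol ring is not C-benzylated) and, on warming, removes the 5-O-methyl group through its six-membered chelate with the C4 carbonyl, while the unchelated 7-, 8- and 5'-methyl ethers should stay.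

**Compound list**

1 | 1,2,3,5-tetramethoxybenzene | COc1cc(OC)c(OC)c(OC)c1 | starting material
2 | benzyloxyacetyl chloride | O=C(Cl)COCc1ccccc1 | starting material
3 | 2-(benzyloxy)-1-(2,3,4,6-tetramethoxyphenyl)ethan-1-one (aluminium-bound, formed in the flask) | O=C(COCc1ccccc1)c1c(OC)c(OC)c(OC)cc1OC | intermediate
4 | 2-(benzyloxy)-1-(2-hydroxy-3,4,6-trimethoxyphenyl)ethan-1-one | O=C(COCc1ccccc1)c1c(O)c(OC)c(OC)cc1OC | intermediate
5 | 2-(benzyloxy)-3-(dimethylamino)-1-(2-hydroxy-3,4,6-trimethoxyphenyl)prop-2-en-1-one (formed in the flask; alkene geometry not fixed, either isomer cyclises) | CN(C)C=C(OCc1ccccc1)C(=O)c1c(O)c(OC)c(OC)cc1OC | intermediate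
6 | 3-(benzyloxy)-5,7,8-trimethoxy-4H-chromen-4-one | COc1cc(OC)c2c(=O)c(OCc3ccccc3)coc2c1OC | intermediate
7 | kojic acid, 5-hydroxy-2-(hydroxymethyl)-4H-pyran-4-one | O=c1cc(CO)occ1O | starting material
8 | 2-(hydroxymethyl)-5-methoxy-4H-pyran-4-one | COc1coc(CO)cc1=O | intermediate
9 | 2-(chloromethyl)-5-methoxy-4H-pyran-4-one | COc1coc(CCl)cc1=O | intermediate
10 | [3-(benzyloxy)-5,7,8-trimethoxy-4-oxo-4H-chromen-2-yl]zinc chloride (LiCl complex, formed in the flask) | COc1cc(OC)c2c(=O)c(OCc3ccccc3)c([Zn]Cl)oc2c1OC | intermediate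
11 | 3-(benzyloxy)-5,7,8-trimethoxy-2-[(5-methoxy-4-oxo-4H-pyran-2-yl)methyl]-4H-chromen-4-one | COc1cc(OC)c2c(=O)c(OCc3ccccc3)c(Cc3cc(=O)c(OC)co3)oc2c1OC | intermediate
12 | 6-[3-(benzyloxy)-5,7,8-trimethoxy-4-oxo-4H-chromen-2-yl]-2-methoxy-3,5-dioxohexanal (formed in the flask; drawn as the tricarbonyl tautomer, present as its enolates, C2 configurationally labile) | COc1cc(OC)c2c(=O)c(OCc3ccccc3)c(CC(=O)CC(=O)C(OC)C=O)oc2c1OC | intermediate
13 | 3-(benzyloxy)-2-(2,4-dihydroxy-5-methoxyphenyl)-5,7,8-trimethoxy-4H-chromen-4-one | COc1cc(-c2oc3c(OC)c(OC)cc(OC)c3c(=O)c2OCc2ccccc2)c(O)cc1O | intermediate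
14 | 2-(2,4-dihydroxy-5-methoxyphenyl)-3,5-dihydroxy-7,8-dimethoxy-4H-chromen-4-one (CNP0319239.0, achiral) | COc1cc(-c2oc3c(OC)c(OC)cc(O)c3c(=O)c2O)c(O)cc1O | target

**Step count and risks**

Total step count: 7. Longest linear sequence: 5 steps (steps 1, 2, 5, 6, 7 from 1; equally steps 3, 4, 5, 6, 7 from 7).

Steps most likely to fail:

Step 6. Hydroxide may attack the chromone (opening of ring C and retro-Claisen scission) or cleave the formyl carbon from the opened chain faster than the chain folds, and an opened chain that has not yet cyclised simply re-closes to the pyranone on acidification. The fallback sets out from 11 and separates ring opening from ring closure. Pyrrolidine (3 equiv, EtOH, 25 °C) should add to C6 and open the pyranone to the vinylogous amide 6-[3-(benzyloxy)-5,7,8-trimethoxy-4-oxo-4H-chromen-2-yl]-2-methoxy-1-(pyrrolidin-1-yl)hex-1-ene-3,5-dione F1, which is not a formyl ketone and cannot lose its terminal carbon by retro-Claisen cleavage. Warming F1 in AcOH (80 °C) should let the chromone-activated methylene add to the enaminone carbon, expel pyrrolidine and aromatise, coming back to the route at 13.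

Step 5. Zincation may take place in part at C6–H between the two methoxy groups of ring A, the chromonylzinc may be protonated by the acidic methylene of the product as it forms, and the palladium adduct of the chloride may homocouple. The fallback sets out from 9 (with 6) and reverses the polarity of the bond formation. Zinc insertion into 9 (Zn dust, LiCl, THF, 25 °C) should give [(5-methoxy-4-oxo-4H-pyran-2-yl)methyl]zinc chloride F2. Chromone 6 is activated with TMSOTf (CH2Cl2, −78 °C) as 3-(benzyloxy)-5,7,8-trimethoxy-4-[(trimethylsilyl)oxy]chromenylium trifluoromethanesulfonate F3. Addition of the zinc reagent to C2 of this benzopyrylium salt gives the silyl enol ether 3-(benzyloxy)-5,7,8-trimethoxy-2-[(5-methoxy-4-oxo-4H-pyran-2-yl)methyl]-4-[(trimethylsilyl)oxy]-2H-chromene F4 (racemic at C2). Saegusa–Ito oxidation (Pd(OAc)2, MeCN, 25 °C) then restores the C2=C3 double bond and comes back to the route at 11.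

Step 1. The Lewis acid may cleave the benzyl ether in competition with the ortho-methyl ether, so that debenzylated or over-dealkylated ketones form. The fallback sets out from 1 and introduces the benzyl group only after all Lewis-acid chemistry:
- Friedel–Crafts acetylation (AcCl, AlCl3, Et2O) passes through 1-(2,3,4,6-tetramethoxyphenyl)ethan-1-one F5 and should give, by the same chelation-controlled demethylation, 1-(2-hydroxy-3,4,6-trimethoxyphenyl)ethan-1-one F6.
- DMF-DMA (toluene, 100 °C; then AcOH) closes, by way of (E)-3-(dimethylamino)-1-(2-hydroxy-3,4,6-trimethoxyphenyl)prop-2-en-1-one F7, the chromone 5,7,8-trimethoxy-4H-chromen-4-one F8.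
- Epoxidation of the C2=C3 bond with dimethyldioxirane (acetone, 0 °C) gives 2,3-epoxy-5,7,8-trimethoxy-2,3-dihydro-4H-chromen-4-one F9 (racemic), which TsOH in CH2Cl2 isomerises to 3-hydroxy-5,7,8-trimethoxy-4H-chromen-4-one F10.
- Benzylation (BnBr, K2CO3, DMF) comes back to the route at 6.

**Further compounds**

F1 | step 6 | 6-[3-(benzyloxy)-5,7,8-trimethoxy-4-oxo-4H-chromen-2-yl]-2-methoxy-1-(pyrrolidin-1-yl)hex-1-ene-3,5-dione (alkene geometry not fixed) | COc1cc(OC)c2c(=O)c(OCc3ccccc3)c(CC(=O)CC(=O)C(OC)=CN3CCCC3)oc2c1OC
F2 | step 5 | [(5-methoxy-4-oxo-4H-pyran-2-yl)methyl]zinc chloride | COc1coc(C[Zn]Cl)cc1=O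
F3 | step 5 | 3-(benzyloxy)-5,7,8-trimethoxy-4-[(trimethylsilyl)oxy]chromenylium trifluoromethanesulfonate | COc1cc(OC)c2c(O[Si](C)(C)C)c(OCc3ccccc3)c[o+]c2c1OC.[O-]S(=O)(=O)C(F)(F)F
F4 | step 5 | 3-(benzyloxy)-5,7,8-trimethoxy-2-[(5-methoxy-4-oxo-4H-pyran-2-yl)methyl]-4-[(trimethylsilyl)oxy]-2H-chromene (racemic) | COc1cc(OC)c2c(OC(Cc3cc(=O)c(OC)co3)C(OCc3ccccc3)=C2O[Si](C)(C)C)c1OC
F5 | step 1 | 1-(2,3,4,6-tetramethoxyphenyl)ethan-1-one | CC(=O)c1c(OC)c(OC)c(OC)cc1OC
F6 | step 1 | 1-(2-hydroxy-3,4,6-trimethoxyphenyl)ethan-1-one | CC(=O)c1c(O)c(OC)c(OC)cc1OC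
F7 | step 1 | (E)-3-(dimethylamino)-1-(2-hydroxy-3,4,6-trimethoxyphenyl)prop-2-en-1-one | CN(C)/C=C/C(=O)c1c(O)c(OC)c(OC)cc1OC
F8 | step 1 | 5,7,8-trimethoxy-4H-chromen-4-one | COc1cc(OC)c2c(=O)ccoc2c1OC
F9 | step 1 | 2,3-epoxy-5,7,8-trimethoxy-2,3-dihydro-4H-chromen-4-one (racemic, cis-fused oxirane) | COc1cc(OC)c2C(=O)C3OC3Oc2c1OC
F10 | step 1 | 3-hydroxy-5,7,8-trimethoxy-4H-chromen-4-one | COc1cc(OC)c2c(=O)c(O)coc2c1OC
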